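**Retrosynthetic overview**
1. Last bond: aryl–C(sp3) bond of the 3-hydroxypropyl chain, by B-alkyl Suzuki–Miyaura coupling of aryl bromide 12 with hydroborated allyl alcohol.
2. Key bond: C1–C2 of the propanol unit (C7–C8 in neolignan numbering), made together with both stereocentres by a decarboxylative photoredox/chiral-chromium radical coupling of racemic acid 11 with aldehyde 6.
3. Acid 11: Williamson ether from 4-bromoguaiacol 9 (catechol, two steps) and 2-bromopropanoic acid.
4. Aldehyde 6: from p-cresol by bromination/hydrolysis, then Cu-catalysed methoxylation and O-methylation in one pot.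
5. No ring is constructed; ring A comes intact from p-cresol and ring B from catechol.

Assumption: 2-bromopropanoic acid 10 is used as the racemate, and L* means the enantiomer of the bis(oxazoline) ligand that a first screen shows to give (1R,2R)-12.

**Step 1**
Reactants: 1 p-cresol (4-methylphenol)
Product: 4 3,5-dibromo-4-hydroxybenzaldehyde, via 2,6-dibromo-4-methylphenol 2 (not isolated), via 2,6-dibromo-4-(dibromomethyl)phenol 3 (not isolated)
Conditions: Br2 (2.05 equiv), o-dichlorobenzene, 35 °C; Br2 (2.05 equiv), 150–160 °C; then H2O, 100 °C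
Reagents that add atoms: bromine BrBr; water O
Why: Electrophilic aromatic bromination at both positions ortho to OH, then thermal benzylic dibromination and hydrolysis of the benzal bromide to the aldehyde; no stereocentre.

**Step 2**
Reactants: 4 3,5-dibromo-4-hydroxybenzaldehyde
Product: 6 3,4,5-trimethoxybenzaldehyde, via sodium 4-formyl-2,6-dimethoxyphenolate 5 (not isolated)
Conditions: NaOMe (4 equiv), CuCl (5 mol%), DMF/MeOH, 100 °C; then MeI (3 equiv), 40 °C
Reagents that add atoms: sodium methoxide [Na+].[O-]C; iodomethane CI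
Why: Ullmann-type Cu-catalysed methoxylation of the two C–Br bonds ortho to the phenoxide, then Williamson O-methylation of the phenoxide in the same pot; no stereocentre.

**Step 3**
Reactants: 7 catechol (1.5 equiv)
Product: 8 guaiacol (2-methoxyphenol)
Conditions: MeI (1.0 equiv), K2CO3 (1.0 equiv), acetone, reflux
Reagents that add atoms: iodomethane CI
Why: Williamson mono-O-methylation of the catechol monoanion, with excess catechol limiting dimethylation; veratrole and catechol are removed by base/water extraction.

**Step 4**
Reactants: 8 guaiacol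
Product: 9 4-bromo-2-methoxyphenol
Conditions: NBS (1.0 equiv), MeCN, 0 °C to rt
Reagents that add atoms: N-bromosuccinimide O=C1CCC(=O)N1Br
Why: Electrophilic aromatic bromination para to the free OH, which is the stronger director; no stereocentre.

**Step 5**
Reactants: 9 4-bromo-2-methoxyphenol; 10 2-bromopropanoic acid (racemic, 1.5 equiv)
Product: 11 rac-2-(4-bromo-2-methoxyphenoxy)propanoic acid
Conditions: NaOH (4 equiv), H2O, reflux; then HCl to pH 1
Reagents that add atoms: none
Why: Williamson ether synthesis (SN2 of the phenoxide on the α-bromo carboxylate); the new centre is left racemic on purpose because step 6 erases it.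

**Step 6 (key step)**
Reactants: 11 rac-2-(4-bromo-2-methoxyphenoxy)propanoic acid (1.5 equiv); 6 3,4,5-trimethoxybenzaldehyde
Product: 12 (1R,2R)-2-(4-bromo-2-methoxyphenoxy)-1-(3,4,5-trimethoxyphenyl)propan-1-ol
Conditions: CrCl2 (10 mol%), L* = (S,R)-indane-BOX, 2,2'-(propane-2,2-diyl)bis[(3aS,8aR)-3a,8a-dihydro-8H-indeno[1,2-d]oxazole] (12 mol%), 4CzIPN (2 mol%), Cs2CO3 (0.3 equiv), THF, 450 nm LEDs, 20 °C
Reagents that add atoms: none
Why: Proposed new method: excited 4CzIPN oxidises the carboxylate of 11, and loss of CO2 gives a planar α-aryloxyethyl radical, so the racemic centre is erased; ligated divalent chromium traps this radical as a configurationally labile alkylchromium species (trivalent chromium, reversible Cr–C homolysis), which adds to aldehyde 6 in a closed, ligand-organised transition state, so both new centres are set under Curtin–Hammett control by the bis(oxazoline); the threo (1R,2R) isomer is expected from the arrangement with the aryloxy oxygen gauche to the chromium-bound carbonyl oxygen and C–H facing the aldehyde aryl group; protonolysis of the chromium alkoxide by 11 and reduction of trivalent to divalent chromium by the reduced photocatalyst close the cycles; the closest known reaction types are photoredox/chromium Nozaki–Hiyama–Kishi-type radical-polar crossover additions of α-amino and α-oxy alkyl radicals to aldehydes and chromium/bis(oxazoline)-catalysed enantioselective allylations and aza-pinacol couplings.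

**Step 7**
Reactants: 12 (1R,2R)-2-(4-bromo-2-methoxyphenoxy)-1-(3,4,5-trimethoxyphenyl)propan-1-ol; 13 allyl alcohol (1.5 equiv)
Product: 15 surinamensinol A, (1R,2R)-2-[4-(3-hydroxypropyl)-2-methoxyphenoxy]-1-(3,4,5-trimethoxyphenyl)propan-1-ol, via B-[3-(9-BBN-oxy)propyl]-9-BBN 14 (not isolated)
Conditions: 13, 9-BBN (2.2 equiv per 13), THF, 0 °C to rt; then 12, Pd(dppf)Cl2 (5 mol%), 3 M aq. NaOH, THF/DMF, 65 °C
Reagents that add atoms: none
Why: Anti-Markovnikov hydroboration of allyl alcohol (the first 9-BBN equivalent is consumed by O–H) and B-alkyl Suzuki–Miyaura coupling with the aryl bromide, with aqueous base cleaving the O–B bond; the two stereocentres carry no acidic C–H and see no acid, so they are untouched.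

**Compound list**
1 | p-cresol (4-methylphenol) | Cc1ccc(O)cc1 | starting material
2 | 2,6-dibromo-4-methylphenol | Cc1cc(Br)c(O)c(Br)c1 | intermediate (not isolated)
3 | 2,6-dibromo-4-(dibromomethyl)phenol | BrC(Br)c1cc(Br)c(O)c(Br)c1 | intermediate (not isolated)
4 | 3,5-dibromo-4-hydroxybenzaldehyde | O=Cc1cc(Br)c(O)c(Br)c1 | intermediate
5 | sodium 4-formyl-2,6-dimethoxyphenolate | [Na+].[O-]c1c(OC)cc(C=O)cc1OC | intermediate (not isolated)
6 | 3,4,5-trimethoxybenzaldehyde | COc1cc(C=O)cc(OC)c1OC | intermediate
7 | catechol (benzene-1,2-diol) | Oc1ccccc1O | starting material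
8 | guaiacol (2-methoxyphenol) | COc1ccccc1O | intermediate
9 | 4-bromo-2-methoxyphenol | COc1cc(Br)ccc1O | intermediate
10 | 2-bromopropanoic acid (racemic) | CC(Br)C(O)=O | starting material
11 | rac-2-(4-bromo-2-methoxyphenoxy)propanoic acid | COc1cc(Br)ccc1OC(C)C(O)=O | intermediate
12 | (1R,2R)-2-(4-bromo-2-methoxyphenoxy)-1-(3,4,5-trimethoxyphenyl)propan-1-ol | COc1cc(Br)ccc1O[C@H](C)[C@H](O)c1cc(OC)c(OC)c(OC)c1 | intermediate
13 | allyl alcohol (prop-2-en-1-ol) | C=CCO | starting material
14 | 9-[3-(9-borabicyclo[3.3.1]nonan-9-yloxy)propyl]-9-borabicyclo[3.3.1]nonane | B1(CCCOB2C3CCCC2CCC3)C2CCCC1CCC2 | intermediate (not isolated)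
15 | surinamensinol A, (1R,2R)-2-[4-(3-hydroxypropyl)-2-methoxyphenoxy]-1-(3,4,5-trimethoxyphenyl)propan-1-ol | COc1cc(CCCO)ccc1O[C@H](C)[C@H](O)c1cc(OC)c(OC)c(OC)c1 | target

**Step count**
Total: 7 steps. Longest linear sequence: 5 steps (7 → 8 → 9 → 11 → 12 → 15). The ring A branch (1 → 4 → 6) is 2 steps and joins at step 6.

**Steps most likely to fail, with fallbacks**

Step 6 is the main risk: the enantio- and diastereoselectivity of the chromium step are untested for an α-aryloxyalkyl radical, and the erythro isomer may compete. The fallback sets out from 6 and 9 and returns at 12; it makes the C–O bond by polar chemistry and sets the stereocentres by a reductive dynamic kinetic resolution. Aldehyde 6 is treated with EtMgBr (THF, 0 °C) to give 1-(3,4,5-trimethoxyphenyl)propan-1-ol F1. MnO2 (CH2Cl2, rt) oxidises it to 1-(3,4,5-trimethoxyphenyl)propan-1-one F2. CuBr2 (EtOAc/CHCl3, reflux) gives racemic 2-bromo-1-(3,4,5-trimethoxyphenyl)propan-1-one F3. Phenol 9 with K2CO3 in acetone displaces the bromide to give racemic 2-(4-bromo-2-methoxyphenoxy)-1-(3,4,5-trimethoxyphenyl)propan-1-one F4. Noyori-type hydrogenation (RuCl2(xylbinap)(daipen) with a matched ligand pair of the appropriate handedness as chosen by screen, t-BuOK, i-PrOH, H2) then reduces the ketone while base racemises its α-centre; hydride delivery in the non-chelated Felkin–Anh sense should give threo (1R,2R)-12.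

Step 7 is the second risk: the O-borylated alkylborane may transmetalate slowly onto an electron-rich aryl bromide late in the route. The fallback sets out from 12 and returns at 15. Sonogashira coupling of 12 with propargyl alcohol (PdCl2(PPh3)2, CuI, Et3N, 70 °C) gives 3-{4-[(1R,2R)-1-hydroxy-1-(3,4,5-trimethoxyphenyl)propan-2-yl]oxy-3-methoxyphenyl}prop-2-yn-1-ol F5. Hydrogenation of the alkyne (H2 1 atm, Pd/C, EtOAc, rt, stopped after two equivalents of H2 so the benzylic C–O bond is not cleaved) gives 15.

Step 2 is the third risk: the telescoped methoxylation/methylation may stall at the mono-methoxy stage or lose MeI to excess methoxide. The fallback sets out from 4 and returns at 6. Copper-mediated hydroxylation of both C–Br bonds (aq. NaOH, copper powder, reflux under N2, then HCl) gives 3,4,5-trihydroxybenzaldehyde F6. Exhaustive O-methylation (MeI, K2CO3, DMF, 40 °C) then gives 6.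

**Further compounds**
F1 | step 6 | 1-(3,4,5-trimethoxyphenyl)propan-1-ol (racemic) | CCC(O)c1cc(OC)c(OC)c(OC)c1
F2 | step 6 | 1-(3,4,5-trimethoxyphenyl)propan-1-one | CCC(=O)c1cc(OC)c(OC)c(OC)c1
F3 | step 6 | 2-bromo-1-(3,4,5-trimethoxyphenyl)propan-1-one (racemic) | CC(Br)C(=O)c1cc(OC)c(OC)c(OC)c1
F4 | step 6 | 2-(4-bromo-2-methoxyphenoxy)-1-(3,4,5-trimethoxyphenyl)propan-1-one (racemic) | COc1cc(Br)ccc1OC(C)C(=O)c1cc(OC)c(OC)c(OC)c1
F5 | step 7 | 3-{4-[(1R,2R)-1-hydroxy-1-(3,4,5-trimethoxyphenyl)propan-2-yl]oxy-3-methoxyphenyl}prop-2-yn-1-ol | COc1cc(C#CCO)ccc1O[C@H](C)[C@H](O)c1cc(OC)c(OC)c(OC)c1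
F6 | step 2 | 3,4,5-trihydroxybenzaldehyde | O=Cc1cc(O)c(O)c(O)c1
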